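**Retrosynthetic overview**
1. Target 25 ⇐ C8 angeloylation and C9 desilylation of lactone alcohol 21 ⇐ trans-fused α-methylene lactone 20 ⇐ 1,2-reduction/lactonization of ten-membered keto diester 18.
2. Ten-membered ring (key step): 18 ⇐ three-carbon ring expansion of cycloheptenone 14. Allylation of the ring ketone closes a five-membered ring; retro-aldol opening of the fusion bond with loss of chloride then gives the ten-membered ring and C1=C10.
3. 14 ⇐ chloro-aldol union (C9–C10 bond, C1–Cl handle) of cross-conjugated dienone ester 6 with α-alkoxy aldehyde 11.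
4. 6 ⇐ one-carbon ring expansion of 3-methylcyclohex-2-enone with methyl diazoacetate, then dehydrogenation. 11 ⇐ 2-vinyloxirane by Pd-catalysed asymmetric etherification, cross-metathesis and oxidation.
5. Ring order: six-membered (bought) → seven → transient five/seven bicycle → ten-membered carbocycle → γ-lactone.

Assumptions: atom labels C1–C15 follow germacrane numbering of 25 (lactone C6–O–C12, ester C14 on C10); PMB and TES are protecting groups, so 4-methoxybenzyl alcohol and TESOTf are reagents; the (R,R)-Trost ligand is taken to give (S)-8 (otherwise the (S,S)-ligand is used); methyl diazoacetate is bought as a solution or made from glycine methyl ester hydrochloride.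

**Step 1**
Reactants: 1 3-methylcyclohex-2-en-1-one; 2 methyl diazoacetate
Product: 3 methyl 4-methyl-2-oxocyclohept-3-ene-1-carboxylate
Conditions: BF3·OEt2, CH2Cl2, 0 °C to rt
Reagents that add atoms: none
Why: Lewis-acid-promoted diazoacetate homologation of a ketone (Tiffeneau–Demjanov-type 1,2-shift), in which the sp3 α-carbon migrates in preference to the vinyl carbon so the enone stays conjugated and the new ester-bearing carbon (C10) sits between C6 and C1.

**Step 2**
Reactants: 3 methyl 4-methyl-2-oxocyclohept-3-ene-1-carboxylate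
Product: 6 methyl 5-methyl-7-oxocyclohepta-1,5-diene-1-carboxylate, via selenide 4 (not isolated), via selenoxide 5 (not isolated)
Conditions: PhSeCl, pyridine, CH2Cl2, 0 °C; then 30% H2O2, 0 °C to rt; used crude
Reagents that add atoms: none
Why: α-selenenylation of the β-keto ester followed by selenoxide syn-elimination (Reich dehydrogenation), which can only eliminate toward the ring CH2 (C1) and so gives the C10=C1 alkylidene β-keto ester.

**Step 3**
Reactants: 7 2-vinyloxirane (racemic)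
Product: 8 (2S)-2-[(4-methoxybenzyl)oxy]but-3-en-1-ol
Conditions: 4-methoxybenzyl alcohol, Pd2(dba)3·CHCl3 (1 mol%), (R,R)-DACH-phenyl Trost ligand (3 mol%), Et3B (1 mol%), CH2Cl2, rt
Reagents that add atoms: 4-methoxybenzyl alcohol, COc1ccc(CO)cc1
Why: Trost dynamic kinetic asymmetric allylic etherification of the vinyl epoxide (zerovalent palladium/boron co-catalysis) delivers the branched ether, and the chiral ligand sets the C8 stereocentre.

**Step 4**
Reactants: 8 (2S)-2-[(4-methoxybenzyl)oxy]but-3-en-1-ol; 9 methyl 2-(bromomethyl)acrylate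
Product: 10 methyl (2Z,4S)-2-(bromomethyl)-5-hydroxy-4-[(4-methoxybenzyl)oxy]pent-2-enoate
Conditions: 9 (4 equiv), Hoveyda–Grubbs second-generation catalyst [RuCl2(H2IMes)(=CH-C6H4-2-OiPr)] (5 mol%), CH2Cl2, 40 °C
Reagents that add atoms: none
Why: olefin cross-metathesis of a terminal alkene with a 1,1-disubstituted acrylate gives the trisubstituted enoate under thermodynamic control, with the C8 chain trans to the ester (Z by CIP); C8 is untouched.

**Step 5**
Reactants: 10 methyl (2Z,4S)-2-(bromomethyl)-5-hydroxy-4-[(4-methoxybenzyl)oxy]pent-2-enoate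
Product: 11 methyl (2Z,4S)-2-(bromomethyl)-4-[(4-methoxybenzyl)oxy]-5-oxopent-2-enoate
Conditions: Dess–Martin periodinane, NaHCO3, CH2Cl2, 0 °C; used at once
Reagents that add atoms: none
Why: Dess–Martin oxidation of the primary alcohol under buffered, non-basic conditions keeps the α-alkoxy stereocentre intact.

**Step 6**
Reactants: 6 methyl 5-methyl-7-oxocyclohepta-1,5-diene-1-carboxylate; 11 methyl (2Z,4S)-2-(bromomethyl)-4-[(4-methoxybenzyl)oxy]-5-oxopent-2-enoate
Product: 13 methyl 7-chloro-1-[(1S,2S,3Z)-4-(bromomethyl)-1-hydroxy-5-methoxy-2-[(4-methoxybenzyl)oxy]-5-oxopent-3-en-1-yl]-4-methyl-2-oxocyclohept-3-ene-1-carboxylate (epimer mixture at ring C1 and C7), via chlorotitanium enolate 12 (not isolated)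
Conditions: TiCl4 (1.1 equiv), CH2Cl2, −78 °C; then 11 premixed with TiCl4 (1.1 equiv), −78 °C
Reagents that add atoms: titanium tetrachloride, Cl[Ti](Cl)(Cl)Cl
Why: TiCl4-mediated chloro-Michael/aldol (halo-aldol) coupling, in which chloride adds to the doubly activated C1 and the chelated titanium enolate attacks the TiCl4-chelated α-alkoxy aldehyde (Cram chelate) to give the 8,9-syn C9 carbinol; the C1 and C10 centres are lost later, so their mixture is harmless.

**Step 7**
Reactants: 13 chloro aldol (as named in step 6)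
Product: 14 methyl 7-chloro-1-[(1S,2S,3Z)-4-(bromomethyl)-5-methoxy-2-[(4-methoxybenzyl)oxy]-5-oxo-1-[(triethylsilyl)oxy]pent-3-en-1-yl]-4-methyl-2-oxocyclohept-3-ene-1-carboxylate
Conditions: TESOTf, 2,6-lutidine, CH2Cl2, −78 °C
Reagents that add atoms: triethylsilyl trifluoromethanesulfonate, CC[Si](CC)(CC)OS(=O)(=O)C(F)(F)F
Why: silyl ether formation blocks retro-aldol at C9–C10 and stops the C9 oxygen from acting as a competing fragmentation trigger in the next step.

**Step 8**
Reactants: 14 TES-protected chloro aldol (as named in step 7)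
Product: 18 dimethyl (1(10)E,4Z)-8-[(4-methoxybenzyl)oxy]-6-oxo-9-[(triethylsilyl)oxy]germacra-1(10),4,11(13)-triene-12,14-dioate (C7 C8 C9 as in 25), via allylsamarium 15 (not isolated), via bicyclic samarium alkoxide 16 (not isolated), via ring-expanded samarium enolate 17 (not isolated)
Conditions: SmI2 (2.2 equiv), THF, −78 °C to 0 °C; pH 7 buffer quench
Reagents that add atoms: none
Why: Proposed new method: SmI2 reduces the allylic bromide to an allylsamarium that is held by the C8 ether oxygen (alkoxy "inside") and adds through its γ-carbon to the ring ketone, closing the five-membered ring with C7 cis to the C8 oxygen; the congested trivalent samarium aldolate then undergoes retro-aldol cleavage of the C6–C10 fusion bond and the resulting ester enolate expels the β-chloride (E1cB, far better leaving group than the β-silyloxy) to give the ring-cis (E) enoate of the ten-membered ring; the closest known reactions are the samarium Barbier allylation with 2-(bromomethyl)acrylates, Trost's fluoride-triggered three-carbon condensative ring expansion of β-keto sulfones and the Grob fragmentation.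

**Step 9**
Reactants: 18 ten-membered keto diester (as named in step 8)
Product: 20 methyl (1(10)E,4Z)-8-[(4-methoxybenzyl)oxy]-12-oxo-9-[(triethylsilyl)oxy]germacra-1(10),4,11(13)-trien-6,12-olid-14-oate (trans-fused lactone; C6–C9 as in 25), via hydroxy diester 19 (not isolated)
Conditions: NaBH4, CeCl3·7H2O, MeOH, −78 °C; then PPTS (cat.), CH2Cl2, rt
Reagents that add atoms: none
Why: Luche 1,2-reduction of the enone with hydride delivered anti to the 1-(methoxycarbonyl)vinyl group on C7 (Felkin–Anh) gives the 6,7-syn alcohol, which lactonizes onto the acrylate ester to the trans-fused α-methylene-γ-lactone.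

**Step 10**
Reactants: 20 PMB/TES-protected lactone (as named in step 9)
Product: 21 methyl (1(10)E,4Z)-8-hydroxy-12-oxo-9-[(triethylsilyl)oxy]germacra-1(10),4,11(13)-trien-6,12-olid-14-oate
Conditions: DDQ, CH2Cl2/pH 7 phosphate buffer, 0 °C
Reagents that add atoms: none
Why: oxidative PMB ether cleavage is selective for the electron-rich benzyl ether and leaves the TES ether, the electron-poor alkenes and the lactone untouched.

**Step 11**
Reactants: 21 C8 alcohol (as named in step 10); 22 angelic acid [(2Z)-2-methylbut-2-enoic acid]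
Product: 24 methyl (1(10)E,4Z)-8-{[(2Z)-2-methylbut-2-enoyl]oxy}-12-oxo-9-[(triethylsilyl)oxy]germacra-1(10),4,11(13)-trien-6,12-olid-14-oate, via mixed anhydride 23 (not isolated)
Conditions: 22, 2,4,6-trichlorobenzoyl chloride, Et3N, toluene, rt; then 21, toluene, 60 °C (no DMAP)
Reagents that add atoms: none
Why: Yamaguchi-type mixed-anhydride esterification without a nucleophilic catalyst acylates the only free hydroxyl (C8) with retention at C8 and avoids angelate-to-tiglate isomerization.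

**Step 12**
Reactants: 24 angelate TES ether (as named in step 11)
Product: 25 methyl (1(10)E,4Z,6R,7S,8S,9S)-8-{[(2Z)-2-methylbut-2-enoyl]oxy}-9-hydroxy-12-oxogermacra-1(10),4,11(13)-trien-6,12-olid-14-oate (CNP0305372.2)
Conditions: HF·pyridine, pyridine/THF, 0 °C
Reagents that add atoms: none
Why: buffered fluoride desilylation frees the C9 hydroxyl under mildly acidic conditions that suppress C8→C9 acyl migration and spare the α-methylene lactone.

**Compound list**
1 | 3-methylcyclohex-2-en-1-one | CC1=CC(=O)CCC1 | starting material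
2 | methyl diazoacetate | COC(=O)C=[N+]=[N-] | starting material
3 | methyl 4-methyl-2-oxocyclohept-3-ene-1-carboxylate (racemic) | COC(=O)C1CCCC(C)=CC1=O | intermediate
4 | methyl 4-methyl-2-oxo-1-(phenylselanyl)cyclohept-3-ene-1-carboxylate | COC(=O)C1([Se]c2ccccc2)CCCC(C)=CC1=O | intermediate
5 | methyl 4-methyl-2-oxo-1-(phenylseleninyl)cyclohept-3-ene-1-carboxylate | COC(=O)C1([Se](=O)c2ccccc2)CCCC(C)=CC1=O | intermediate
6 | methyl 5-methyl-7-oxocyclohepta-1,5-diene-1-carboxylate | COC(=O)C1=CCCC(C)=CC1=O | intermediate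
7 | 2-vinyloxirane (racemic) | C=CC1CO1 | starting material
8 | (2S)-2-[(4-methoxybenzyl)oxy]but-3-en-1-ol | OC[C@@H](OCc1ccc(OC)cc1)C=C | intermediate
9 | methyl 2-(bromomethyl)acrylate | C=C(CBr)C(=O)OC | starting material
10 | methyl (2Z,4S)-2-(bromomethyl)-5-hydroxy-4-[(4-methoxybenzyl)oxy]pent-2-enoate | OC[C@@H](OCc1ccc(OC)cc1)/C=C(\CBr)C(=O)OC | intermediate
11 | methyl (2Z,4S)-2-(bromomethyl)-4-[(4-methoxybenzyl)oxy]-5-oxopent-2-enoate | O=C[C@@H](OCc1ccc(OC)cc1)/C=C(\CBr)C(=O)OC | intermediate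
12 | methyl 7-chloro-4-methyl-2-[(trichlorotitanio)oxy]cyclohepta-1,3-diene-1-carboxylate | COC(=O)C1=C(O[Ti](Cl)(Cl)Cl)C=C(C)CCC1Cl | intermediate
13 | methyl 7-chloro-1-[(1S,2S,3Z)-4-(bromomethyl)-1-hydroxy-5-methoxy-2-[(4-methoxybenzyl)oxy]-5-oxopent-3-en-1-yl]-4-methyl-2-oxocyclohept-3-ene-1-carboxylate (mixture at ring C1, C7) | COC(=O)C1(C(Cl)CCC(C)=CC1=O)[C@H](O)[C@@H](OCc2ccc(OC)cc2)/C=C(\CBr)C(=O)OC | intermediate
14 | triethylsilyl ether of 13 (side chain 1S,2S,3Z) | COC(=O)C1(C(Cl)CCC(C)=CC1=O)[C@H](O[Si](CC)(CC)CC)[C@@H](OCc2ccc(OC)cc2)/C=C(\CBr)C(=O)OC | intermediate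
15 | diiodosamarium allyl species from 14 (Sm on the former CH2Br carbon) | COC(=O)C1(C(Cl)CCC(C)=CC1=O)[C@H](O[Si](CC)(CC)CC)[C@@H](OCc2ccc(OC)cc2)/C=C(\C[Sm](I)I)C(=O)OC | intermediate
16 | diiodosamarium 8-chloro-8a-(methoxycarbonyl)-3-(3-methoxy-3-oxoprop-1-en-2-yl)-2-[(4-methoxybenzyl)oxy]-5-methyl-1-[(triethylsilyl)oxy]-1,2,3,6,7,8-hexahydroazulen-3a-olate (C7, C8, C9 as in 25) | COC(=O)C(=C)[C@@H]1[C@H](OCc2ccc(OC)cc2)[C@@H](O[Si](CC)(CC)CC)C2(C(=O)OC)C(Cl)CCC(C)=CC12O[Sm](I)I | intermediate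
17 | diiodosamarium ester enolate of the ring-opened ten-membered 1-chloro-6-oxo diester | C=C(C(=O)OC)[C@H]1C(=O)/C=C(/C)CCC(Cl)C(=C(OC)O[Sm](I)I)[C@H](O[Si](CC)(CC)CC)[C@H]1OCc2ccc(OC)cc2 | intermediate
18 | dimethyl (1(10)E,4Z)-8-[(4-methoxybenzyl)oxy]-6-oxo-9-[(triethylsilyl)oxy]germacra-1(10),4,11(13)-triene-12,14-dioate | C=C(C(=O)OC)[C@H]1C(=O)/C=C(/C)CC/C=C(/C(=O)OC)[C@H](O[Si](CC)(CC)CC)[C@H]1OCc2ccc(OC)cc2 | intermediate
19 | dimethyl (1(10)E,4Z)-6-hydroxy-8-[(4-methoxybenzyl)oxy]-9-[(triethylsilyl)oxy]germacra-1(10),4,11(13)-triene-12,14-dioate (C6–C9 as in 25) | C=C(C(=O)OC)[C@H]1[C@H](O)/C=C(/C)CC/C=C(/C(=O)OC)[C@H](O[Si](CC)(CC)CC)[C@H]1OCc2ccc(OC)cc2 | intermediate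
20 | methyl (1(10)E,4Z)-8-[(4-methoxybenzyl)oxy]-12-oxo-9-[(triethylsilyl)oxy]germacra-1(10),4,11(13)-trien-6,12-olid-14-oate | C=C1C(=O)O[C@@H]2/C=C(/C)CC/C=C(/C(=O)OC)[C@H](O[Si](CC)(CC)CC)[C@@H](OCc3ccc(OC)cc3)[C@@H]12 | intermediate
21 | methyl (1(10)E,4Z)-8-hydroxy-12-oxo-9-[(triethylsilyl)oxy]germacra-1(10),4,11(13)-trien-6,12-olid-14-oate | C=C1C(=O)O[C@@H]2/C=C(/C)CC/C=C(/C(=O)OC)[C@H](O[Si](CC)(CC)CC)[C@@H](O)[C@@H]12 | intermediate
22 | angelic acid, (2Z)-2-methylbut-2-enoic acid | C/C=C(/C)C(=O)O | starting material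
23 | (2Z)-2-methylbut-2-enoic 2,4,6-trichlorobenzoic anhydride | C/C=C(/C)C(=O)OC(=O)c1c(Cl)cc(Cl)cc1Cl | intermediate
24 | methyl (1(10)E,4Z)-8-{[(2Z)-2-methylbut-2-enoyl]oxy}-12-oxo-9-[(triethylsilyl)oxy]germacra-1(10),4,11(13)-trien-6,12-olid-14-oate | C=C1C(=O)O[C@@H]2/C=C(/C)CC/C=C(/C(=O)OC)[C@H](O[Si](CC)(CC)CC)[C@@H](OC(=O)/C(C)=C\C)[C@@H]12 | intermediate
25 | CNP0305372.2, (6R,7S,8S,9S) | C=C1C(=O)O[C@@H]2/C=C(/C)CC/C=C(/C(=O)OC)[C@H](O)[C@@H](OC(=O)/C(C)=C\C)[C@@H]12 | target

**Totals**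
Total steps: 12. Longest linear sequence: 10 (steps 3–12).

**Three steps most likely to fail**

Step 8 (the proposed new cascade). The samarium alkoxide may lactonize onto the acrylate ester or simply not fragment, and C7 control rests on ether chelation. The fallback sets out from 14 and comes back at 18, using two separate known reactions. Indium powder in THF/H2O performs the Barbier allylation of the ring ketone and gives the bicyclic tertiary alcohol methyl 8-chloro-3a-hydroxy-3-(3-methoxy-3-oxoprop-1-en-2-yl)-2-[(4-methoxybenzyl)oxy]-5-methyl-1-[(triethylsilyl)oxy]-2,3,3a,6,7,8-hexahydroazulene-8a(1H)-carboxylate F1, which is isolated. KN(SiMe3)2 in THF at −78 °C then effects a Wharton–Grob fragmentation of the γ-chloro alkoxide to 18.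

Step 6 (chloro-aldol forming a quaternary carbon). The stabilized titanium enolate may be too unreactive, or TiCl4 may damage the PMB ether. The fallback sets out from 6 and comes back at 18. Thiophenol with catalytic Et3N adds to 6 (sulfa-Michael) to give methyl 4-methyl-2-oxo-7-(phenylsulfanyl)cyclohept-3-ene-1-carboxylate F2. Me3SiCl/Et3N converts it into the silyl enol ether methyl 4-methyl-7-(phenylsulfanyl)-2-[(trimethylsilyl)oxy]cyclohepta-1,3-diene-1-carboxylate F3. A chelation-controlled Mukaiyama aldol with 11 (TiCl4, CH2Cl2, −78 °C) gives the phenylsulfanyl analogue of 13 F4, and TESOTf/2,6-lutidine gives the phenylsulfanyl analogue of 14 F5. Under the step 8 conditions F5 loses thiolate in place of chloride and delivers 18.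

Step 4 (cross-metathesis to a trisubstituted enoate next to an allylic ether). Yield may be low. The fallback sets out from 8 and comes back at 10 by a Morita–Baylis–Hillman route. TBSCl/imidazole gives the silyl ether tert-butyl{[(2S)-2-[(4-methoxybenzyl)oxy]but-3-en-1-yl]oxy}dimethylsilane F6. Ozonolysis (O3, CH2Cl2, −78 °C; PPh3) gives (2R)-3-[(tert-butyldimethylsilyl)oxy]-2-[(4-methoxybenzyl)oxy]propanal F7. Methyl acrylate with DABCO gives the adduct methyl 5-[(tert-butyldimethylsilyl)oxy]-3-hydroxy-4-[(4-methoxybenzyl)oxy]-2-methylidenepentanoate F8 (carbinol mixture). N-Bromosuccinimide/Me2S converts it with allylic transposition into methyl (2Z,4S)-2-(bromomethyl)-5-[(tert-butyldimethylsilyl)oxy]-4-[(4-methoxybenzyl)oxy]pent-2-enoate F9, and HF·pyridine removes the silyl group to give 10.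

**Further compounds**
F1 | step 8 | methyl 8-chloro-3a-hydroxy-3-(3-methoxy-3-oxoprop-1-en-2-yl)-2-[(4-methoxybenzyl)oxy]-5-methyl-1-[(triethylsilyl)oxy]-2,3,3a,6,7,8-hexahydroazulene-8a(1H)-carboxylate | COC(=O)C(=C)[C@@H]1[C@H](OCc2ccc(OC)cc2)[C@@H](O[Si](CC)(CC)CC)C2(C(=O)OC)C(Cl)CCC(C)=CC12O
F2 | step 6 | methyl 4-methyl-2-oxo-7-(phenylsulfanyl)cyclohept-3-ene-1-carboxylate | COC(=O)C1C(Sc2ccccc2)CCC(C)=CC1=O
F3 | step 6 | methyl 4-methyl-7-(phenylsulfanyl)-2-[(trimethylsilyl)oxy]cyclohepta-1,3-diene-1-carboxylate | COC(=O)C1=C(O[Si](C)(C)C)C=C(C)CCC1Sc1ccccc1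
F4 | step 6 | methyl 1-[(1S,2S,3Z)-4-(bromomethyl)-1-hydroxy-5-methoxy-2-[(4-methoxybenzyl)oxy]-5-oxopent-3-en-1-yl]-4-methyl-2-oxo-7-(phenylsulfanyl)cyclohept-3-ene-1-carboxylate | COC(=O)C1(C(Sc2ccccc2)CCC(C)=CC1=O)[C@H](O)[C@@H](OCc2ccc(OC)cc2)/C=C(\CBr)C(=O)OC
F5 | step 6 | triethylsilyl ether of F4 | COC(=O)C1(C(Sc2ccccc2)CCC(C)=CC1=O)[C@H](O[Si](CC)(CC)CC)[C@@H](OCc2ccc(OC)cc2)/C=C(\CBr)C(=O)OC
F6 | step 4 | tert-butyl{[(2S)-2-[(4-methoxybenzyl)oxy]but-3-en-1-yl]oxy}dimethylsilane | CC(C)(C)[Si](C)(C)OC[C@@H](OCc1ccc(OC)cc1)C=C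
F7 | step 4 | (2R)-3-[(tert-butyldimethylsilyl)oxy]-2-[(4-methoxybenzyl)oxy]propanal | CC(C)(C)[Si](C)(C)OC[C@@H](OCc1ccc(OC)cc1)C=O
F8 | step 4 | methyl 5-[(tert-butyldimethylsilyl)oxy]-3-hydroxy-4-[(4-methoxybenzyl)oxy]-2-methylidenepentanoate (C4 as in 8, mixture at C3) | CC(C)(C)[Si](C)(C)OC[C@@H](OCc1ccc(OC)cc1)C(O)C(=C)C(=O)OC
F9 | step 4 | methyl (2Z,4S)-2-(bromomethyl)-5-[(tert-butyldimethylsilyl)oxy]-4-[(4-methoxybenzyl)oxy]pent-2-enoate | CC(C)(C)[Si](C)(C)OC[C@@H](OCc1ccc(OC)cc1)/C=C(\CBr)C(=O)OC
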